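**Plan**
- Numbering used: quinone carbons C1–C4, ring-fusion carbons C4a/C8a, 5-OH, 7-Me; the chromone is attached through its C8 to C2.
- Retrosynthesis: the C1–C2 and C3–C4 bonds are cut first. This takes out C2=C3 with its aryl group as a terminal arylalkyne and leaves a benzocyclobutene-1,2-dione. It is possible because the carbonyl carbons C1 and C4 sit on the adjacent benzo carbons C8a and C4a, so joining them gives a strained four-membered diketone ring (C1, C4, C4a, C8a) whose C1–C4 bond opens on a low-valent metal.
- Further cuts: alkyne–C8 bond of the chromone (Sonogashira), chromone C5–CO2 bond (carbonylation of a triflate), C8–I bond, pyranone ring (symmetric acetophenone plus one carbon); the dione goes back to an aryne and a tetraoxygenated alkene.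
- Forward: pyranone ring first, then C8 iodide, C5 triflate, alkyne and benzyl ester. The four-membered dione is made separately by aryne [2+2]. The quinone ring is formed last, by enlarging the four-membered ring with the two alkyne carbons; one dealkylation step ends the route.
- Stereochemistry: the target has no stereocentre and no defined axis, so nothing is to be controlled. The selectivity problem is regiochemical: the aryl group must end on the carbon next to the carbonyl remote from the 5-oxygen.

Key step: step 10

Remark: 1,2-diethoxy-1,2-bis(trimethylsilyloxy)ethene, 1-(2,6-dihydroxy-4-methylphenyl)ethan-1-one and ClCo(PPh3)3 are taken as purchasable, and the aryl–quinone axis is treated as freely rotating.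

**Step 1**
Reactants: 1 1-bromo-3-methoxy-5-methylbenzene; 2 1,2-diethoxy-1,2-bis(trimethylsilyloxy)ethene
Product: 5 3-methoxy-5-methylbenzocyclobutene-1,2-dione, via 3-methoxy-5-methylbenzyne 3 (not isolated), via silyl ketal cycloadduct 4 (not isolated)
Conditions: lithium 2,2,6,6-tetramethylpiperidide, THF, −78 °C → rt; then 2 M HCl, THF, rt
Reagents that add atoms: none
Why: Lithiation of 1 between OMe and Br and loss of LiBr should give aryne 3, which undergoes the known aryne [2+2] cycloaddition with oxygenated ketene-acetal-type alkenes (nucleophilic attack, then closure of the aryl anion onto the oxocarbenium ion); both new ring carbons arrive at the ketone oxidation level, so the orientation of addition is irrelevant, and mild acid hydrolysis of 4 unmasks the base-sensitive dione.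

**Step 2**
Reactants: 6 1-(2,6-dihydroxy-4-methylphenyl)ethan-1-one
Product: 8 5-hydroxy-7-methyl-4H-chromen-4-one, via enaminone 7 (not isolated)
Conditions: DMF-DMA, toluene, 90 °C; then conc. HCl, CH2Cl2, rt
Reagents that add atoms: N,N-dimethylformamide dimethyl acetal, COC(OC)N(C)C
Why: Enaminone formation at the acetyl group followed by acid-promoted intramolecular addition–elimination of a phenol is the standard enaminone route to 2,3-unsubstituted chromones, and the two hydroxyls of 6 are equivalent, so only one chromone can form.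

**Step 3**
Reactants: 8 5-hydroxy-7-methyl-4H-chromen-4-one
Product: 9 5-methoxy-7-methyl-4H-chromen-4-one
Conditions: MeI, K2CO3, DMF, 50 °C
Reagents that add atoms: iodomethane, CI
Why: Williamson O-methylation of the hydrogen-bonded 5-OH gives an ether that steers electrophilic substitution to the position para to it and can later be removed under chelation control.

**Step 4**
Reactants: 9 5-methoxy-7-methyl-4H-chromen-4-one
Product: 10 8-iodo-5-methoxy-7-methyl-4H-chromen-4-one
Conditions: NIS, TFA, MeCN, 0 °C → rt
Reagents that add atoms: N-iodosuccinimide, O=C1CCC(=O)N1I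
Why: Electrophilic aromatic iodination should go to C8, which is para to the methoxy group, ortho to the ring oxygen and less hindered than C6 (flanked by OMe and Me), in line with the C8 halogenation of 5-alkoxychromones and 5,7-dialkoxyflavones.

**Step 5**
Reactants: 10 8-iodo-5-methoxy-7-methyl-4H-chromen-4-one
Product: 11 5-hydroxy-8-iodo-7-methyl-4H-chromen-4-one
Conditions: BCl3, CH2Cl2, −78 → 0 °C; then H2O
Reagents that add atoms: none
Why: Chelation-controlled Lewis-acid demethylation: BCl3 bound between the C4 carbonyl and the peri methoxy oxygen cleaves the 5-OMe selectively and leaves the aryl iodide untouched.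

**Step 6**
Reactants: 11 5-hydroxy-8-iodo-7-methyl-4H-chromen-4-one
Product: 12 8-iodo-7-methyl-4-oxo-4H-chromen-5-yl trifluoromethanesulfonate
Conditions: Tf2O, pyridine, CH2Cl2, 0 °C
Reagents that add atoms: trifluoromethanesulfonic anhydride, O=S(=O)(OS(=O)(=O)C(F)(F)F)C(F)(F)F
Why: Standard phenol triflation turns the 5-oxygen into a pseudohalide for the later carbonylation.

**Step 7**
Reactants: 12 8-iodo-7-methyl-4-oxo-4H-chromen-5-yl trifluoromethanesulfonate; 13 ethynyltri(propan-2-yl)silane
Product: 14 7-methyl-4-oxo-8-{[tri(propan-2-yl)silyl]ethynyl}-4H-chromen-5-yl trifluoromethanesulfonate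
Conditions: PdCl2(PPh3)2 (cat.), CuI (cat.), Et3N, THF, rt
Reagents that add atoms: none
Why: Sonogashira coupling; oxidative addition into the C–I bond is much faster than into the aryl triflate at room temperature, so only C8 is alkynylated, and the bulky silyl cap protects the alkyne in the next step.

**Step 8**
Reactants: 14 7-methyl-4-oxo-8-{[tri(propan-2-yl)silyl]ethynyl}-4H-chromen-5-yl trifluoromethanesulfonate
Product: 15 benzyl 7-methyl-4-oxo-8-{[tri(propan-2-yl)silyl]ethynyl}-4H-chromene-5-carboxylate
Conditions: Pd(OAc)2 (cat.), 1,3-bis(diphenylphosphino)propane, CO (1 atm), BnOH, Et3N, DMF, 70 °C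
Reagents that add atoms: carbon monoxide, [C-]#[O+]; benzyl alcohol, OCc1ccccc1
Why: Palladium-catalysed alkoxycarbonylation of an aryl triflate (oxidative addition, CO insertion, alcoholysis of the acylpalladium) installs the carboxyl carbon as a benzyl ester, and the silyl-capped internal alkyne is inert under these conditions.

**Step 9**
Reactants: 15 benzyl 7-methyl-4-oxo-8-{[tri(propan-2-yl)silyl]ethynyl}-4H-chromene-5-carboxylate
Product: 16 benzyl 8-ethynyl-7-methyl-4-oxo-4H-chromene-5-carboxylate
Conditions: Bu4NF, AcOH, THF, 0 °C → rt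
Reagents that add atoms: none
Why: Fluoride-induced protodesilylation of the alkynylsilane; buffering with acetic acid protects the base-sensitive pyranone ring and the benzyl ester.

**Step 10**
Reactants: 5 3-methoxy-5-methylbenzocyclobutene-1,2-dione; 16 benzyl 8-ethynyl-7-methyl-4-oxo-4H-chromene-5-carboxylate
Product: 18 benzyl 8-(5-methoxy-7-methyl-1,4-dioxo-1,4-dihydronaphthalen-2-yl)-7-methyl-4-oxo-4H-chromene-5-carboxylate, via phthaloylcobalt metallacycle 17 (not isolated)
Conditions: ClCo(PPh3)3, PhCl, 25 °C; then 16, AgBF4 (excess), MeCN, 80 °C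
Reagents that add atoms: none
Why: The strained CO–CO bond of the four-membered ring of 5 should add oxidatively to monovalent cobalt to give the five-membered phthaloylcobalt metallacycle 17 (trivalent cobalt); AgBF4 removes chloride and binds free phosphine, alkyne 16 coordinates and inserts into one cobalt–acyl bond to give a seven-membered cobaltacycle, and C–C reductive elimination releases the quinone. The closest known reaction type is the phthaloylcobalt–alkyne naphthoquinone synthesis from benzocyclobutenediones, which accepts terminal alkynes and esters. The six-membered quinone ring is closed by reductive elimination between the cobalt-bound alkenyl carbon and the second acyl carbon, so the four-membered ring is enlarged by the two alkyne carbons in a formal [4+2] union of the C1/C4 diacyl unit with C2≡C3. No stereocentre is formed. The step needs regioselectivity: the unsubstituted alkyne carbon must bond to the acyl carbon next to the methoxy-bearing ring carbon (future C4) and the aryl-bearing carbon to the remote acyl (future C1). This is expected because the methoxy oxygen and the neighbouring acyl oxygen chelate the Lewis acid (silver or the cationic cobalt centre) and make that acyl carbon the electrophilic partner of the more nucleophilic, unhindered alkyne terminus, while the bulky doubly ortho-substituted aryl end stays on cobalt and closes onto the unhindered remote acyl.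

**Step 11**
Reactants: 18 benzyl 8-(5-methoxy-7-methyl-1,4-dioxo-1,4-dihydronaphthalen-2-yl)-7-methyl-4-oxo-4H-chromene-5-carboxylate
Product: 19 8-(5-hydroxy-7-methyl-1,4-dioxo-1,4-dihydronaphthalen-2-yl)-7-methyl-4-oxo-4H-chromene-5-carboxylic acid
Conditions: BCl3 (excess), CH2Cl2, −78 → 0 °C; then H2O
Reagents that add atoms: none
Why: Lewis-acid dealkylation: BCl3 chelated between the C4 quinone carbonyl and the peri 5-OMe cleaves the methyl ether and chloride attack on the activated benzylic carbon cleaves the benzyl ester, under acidic conditions that the quinone and the chromone should both survive.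

**Compound list**
1 | 1-bromo-3-methoxy-5-methylbenzene | COc1cc(C)cc(Br)c1 | starting material
2 | 1,2-diethoxy-1,2-bis(trimethylsilyloxy)ethene | CCOC(O[Si](C)(C)C)=C(OCC)O[Si](C)(C)C | starting material
3 | 3-methoxy-5-methylbenzyne (1,2-didehydro-3-methoxy-5-methylbenzene) | COC1=CC(C)=CC#C1 | intermediate
4 | 7,8-diethoxy-2-methoxy-4-methyl-7,8-bis(trimethylsilyloxy)bicyclo[4.2.0]octa-1,3,5-triene | CCOC1(O[Si](C)(C)C)c2cc(C)cc(OC)c2C1(OCC)O[Si](C)(C)C | intermediate
5 | 3-methoxy-5-methylbenzocyclobutene-1,2-dione (2-methoxy-4-methylbicyclo[4.2.0]octa-1,3,5-triene-7,8-dione) | COc1cc(C)cc2c1C(=O)C2=O | intermediate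
6 | 1-(2,6-dihydroxy-4-methylphenyl)ethan-1-one | CC(=O)c1c(O)cc(C)cc1O | starting material
7 | (E)-1-(2,6-dihydroxy-4-methylphenyl)-3-(dimethylamino)prop-2-en-1-one | CN(C)/C=C/C(=O)c1c(O)cc(C)cc1O | intermediate
8 | 5-hydroxy-7-methyl-4H-chromen-4-one | Cc1cc(O)c2c(=O)ccoc2c1 | intermediate
9 | 5-methoxy-7-methyl-4H-chromen-4-one | COc1cc(C)cc2occc(=O)c12 | intermediate
10 | 8-iodo-5-methoxy-7-methyl-4H-chromen-4-one | COc1cc(C)c(I)c2occc(=O)c12 | intermediate
11 | 5-hydroxy-8-iodo-7-methyl-4H-chromen-4-one | Cc1cc(O)c2c(=O)ccoc2c1I | intermediate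
12 | 8-iodo-7-methyl-4-oxo-4H-chromen-5-yl trifluoromethanesulfonate | Cc1cc(OS(=O)(=O)C(F)(F)F)c2c(=O)ccoc2c1I | intermediate
13 | ethynyltri(propan-2-yl)silane | C#C[Si](C(C)C)(C(C)C)C(C)C | starting material
14 | 7-methyl-4-oxo-8-{[tri(propan-2-yl)silyl]ethynyl}-4H-chromen-5-yl trifluoromethanesulfonate | Cc1cc(OS(=O)(=O)C(F)(F)F)c2c(=O)ccoc2c1C#C[Si](C(C)C)(C(C)C)C(C)C | intermediate
15 | benzyl 7-methyl-4-oxo-8-{[tri(propan-2-yl)silyl]ethynyl}-4H-chromene-5-carboxylate | Cc1cc(C(=O)OCc2ccccc2)c2c(=O)ccoc2c1C#C[Si](C(C)C)(C(C)C)C(C)C | intermediate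
16 | benzyl 8-ethynyl-7-methyl-4-oxo-4H-chromene-5-carboxylate | C#Cc1c(C)cc(C(=O)OCc2ccccc2)c2c(=O)ccoc12 | intermediate
17 | chloro(3-methoxy-5-methylphthaloyl)bis(triphenylphosphine)cobalt (trivalent cobalt, five-membered metallacycle) | O=C1c2cc(C)cc(OC)c2C(=O)[Co-2]1(Cl)([P+](c3ccccc3)(c3ccccc3)c3ccccc3)[P+](c3ccccc3)(c3ccccc3)c3ccccc3 | intermediate
18 | benzyl 8-(5-methoxy-7-methyl-1,4-dioxo-1,4-dihydronaphthalen-2-yl)-7-methyl-4-oxo-4H-chromene-5-carboxylate | COc1cc(C)cc2c1C(=O)C=C(c1c(C)cc(C(=O)OCc3ccccc3)c3c(=O)ccoc13)C2=O | intermediate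
19 | 8-(5-hydroxy-7-methyl-1,4-dioxo-1,4-dihydronaphthalen-2-yl)-7-methyl-4-oxo-4H-chromene-5-carboxylic acid | Cc1cc(O)c2c(c1)C(=O)C(c1c(C)cc(C(=O)O)c3c(=O)ccoc13)=CC2=O | target

**Count**
Total steps: 11. Longest linear sequence: 10 steps (6 to 19, steps 2 to 11); step 1 supplies the second branch.

**Steps most likely to fail**

Step 10. Regiocontrol in the alkyne insertion may be lost, since either cobalt–acyl bond can take up the unsubstituted alkyne carbon; silver acetylide formation or alkyne oligomerization may also compete. The fallback sets out from alkyne 16 and gives up the four-membered precursor. Commercial 1-bromo-2-methoxy-4-methylbenzene is lithiated (n-BuLi, THF, −78 °C), added to Cr(CO)6 and O-methylated (Me3OBF4) to give pentacarbonyl[methoxy(2-methoxy-4-methylphenyl)methylidene]chromium F1. Dötz benzannulation of F1 with 16 (THF, 55 °C) can only close at the one free ortho position of the aryl group and places the alkyne substituent next to the new phenol carbon. After loss of chromium it should give benzyl 8-(1-hydroxy-4,5-dimethoxy-7-methylnaphthalen-2-yl)-7-methyl-4-oxo-4H-chromene-5-carboxylate F2. Oxidation of F2 with (NH4)2Ce(NO3)6 in aqueous MeCN gives 18, where the route is rejoined.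

Step 1. The hindered tetraoxygenated alkene may trap the aryne inefficiently, with amide addition to the aryne or silyl transfer competing. The fallback sets out from 1. NaNH2 and 1,1-diethoxyethene in refluxing THF (aryne [2+2] with a simple ketene acetal) should give 7,7-diethoxy-5-methoxy-3-methylbicyclo[4.2.0]octa-1,3,5-triene F3. Aqueous HCl gives the ketone 5-methoxy-3-methylbicyclo[4.2.0]octa-1,3,5-trien-7-one F4. Radical bromination of its ring CH2 (NBS, 2 equiv, AIBN, PhCF3, reflux) gives 8,8-dibromo-5-methoxy-3-methylbicyclo[4.2.0]octa-1,3,5-trien-7-one F5, though the aryl methyl group may compete for bromine. Hydrolysis with AgO2CCF3 in aqueous MeCN returns to dione 5.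

Step 4. Iodination may occur at C6 or at the pyranone C3 instead of C8. The fallback sets out from 6 and fixes the iodine before the pyranone ring exists. Mono-O-methylation (MeI, 1 equiv, K2CO3, acetone) gives 1-(2-hydroxy-6-methoxy-4-methylphenyl)ethan-1-one F6. Phenol-directed iodination ortho to the free hydrogen-bonded hydroxyl, which is also para to OMe (benzyltrimethylammonium dichloroiodate, CaCO3, CH2Cl2–MeOH), gives 1-(2-hydroxy-3-iodo-6-methoxy-4-methylphenyl)ethan-1-one F7. DMF-DMA then gives (E)-3-(dimethylamino)-1-(2-hydroxy-3-iodo-6-methoxy-4-methylphenyl)prop-2-en-1-one F8, which closes with HCl to 10.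

**Further compounds**
F1 | step 10 | pentacarbonyl[methoxy(2-methoxy-4-methylphenyl)methylidene]chromium | COC(c1ccc(C)cc1OC)=[Cr](=C=O)(=C=O)(=C=O)(=C=O)=C=O
F2 | step 10 | benzyl 8-(1-hydroxy-4,5-dimethoxy-7-methylnaphthalen-2-yl)-7-methyl-4-oxo-4H-chromene-5-carboxylate | Oc1c(c3c(C)cc(C(=O)OCc4ccccc4)c4c(=O)ccoc34)cc(OC)c2c(OC)cc(C)cc12
F3 | step 1 | 7,7-diethoxy-5-methoxy-3-methylbicyclo[4.2.0]octa-1,3,5-triene | CCOC1(OCC)Cc2cc(C)cc(OC)c12
F4 | step 1 | 5-methoxy-3-methylbicyclo[4.2.0]octa-1,3,5-trien-7-one | O=C1Cc2cc(C)cc(OC)c12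
F5 | step 1 | 8,8-dibromo-5-methoxy-3-methylbicyclo[4.2.0]octa-1,3,5-trien-7-one | O=C1c2c(OC)cc(C)cc2C1(Br)Br
F6 | step 4 | 1-(2-hydroxy-6-methoxy-4-methylphenyl)ethan-1-one | CC(=O)c1c(O)cc(C)cc1OC
F7 | step 4 | 1-(2-hydroxy-3-iodo-6-methoxy-4-methylphenyl)ethan-1-one | CC(=O)c1c(OC)cc(C)c(I)c1O
F8 | step 4 | (E)-3-(dimethylamino)-1-(2-hydroxy-3-iodo-6-methoxy-4-methylphenyl)prop-2-en-1-one | CN(C)/C=C/C(=O)c1c(OC)cc(C)c(I)c1O
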